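The earlier runs and the new flask were computed for an exercise, and the scatter is random.

4 questions stand on this flask, and one reckoned time carries them.

| flask | solid substrate | target | remark | time |
|---|---|---|---|---|
| teal | 0.14 M | 0.010 M | run made earlier |  |
| grey | 0.22 M | 0.010 M | run made earlier |  |
| flask | 0.10 M | 0.0100 M |  | 2.0 min |

| run | time / s | target / % |
|---|---|---|
| teal | 12.0 | 12 |
| teal | 20.0 | 19 |
| teal | 25.0 | 27 |
| teal | 40.0 | 45 |
| teal | 50.0 | 61 |
| teal | 80.0 | 74 |
| grey | 12.0 | 7 |
| grey | 20.0 | 12 |
| grey | 25.0 | 18 |
| grey | 40.0 | 31 |
| grey | 50.0 | 39 |
| grey | 80.0 | 61 |

(scatter of a reading: 1.5 percentage points)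

- time up to 2.0 min at which target stands highest
- the amount of target, in percent of the solid substrate charged, at that time
- earliest time at which at least nineteen twentieths of that best amount are there, in min
- latest time at which they still are, in min

- solid, in amounts per volume of the solution: solid substrate
- at the start none of the solid substrate is in solution

What do the earlier runs show? Multiply each percentage by its charge. In the grey run [target] climbs at 0.00175 M s⁻¹ from first to last reading, and in the teal run at 0.00181 M s⁻¹ up to 50.0 s. The two agree although the charges differ, so I read the rise as zero-order in the charge and call it the feed rate.

How long does a charge last? Work with the fraction left: one minus feed rate times time over charge. For this flask it reaches zero at charge over feed rate, 0.954 min, the emptying time.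

Does target follow the line that far? Not in the teal run. Its emptying time is 80.1 s, and at 80.0 s, about that time, target reads 74%. Counting off the target charged at the start, 33.1% of the teal charge is not seen as target in that reading. The grey run still climbs from 39% to 61% up to 80.0 s, a time before its emptying time of 126 s.

So where is the top? The teal run was on the line at 50.0 s, and that time scaled by charge gives 0.595 min for this flask. I commit to a top between 0.595 min and 0.954 min.

The forecast puts the top at 0.77 min with 78%, and the level from 0.68 min to 0.97 min, reasoning that “target seems to be lost once the substrate runs low”.

The flask tops at 0.866 min with 84.6%, and stands at the asked share of that or above from 0.788 min to 1.04 min.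

    starting material → target (k = 3.09 × 10⁻⁴ s⁻¹)
    starting material + target → 2 target (k = 4.35 M⁻¹ s⁻¹)
    starting material ⇌ dormant form (K = 1.02, k = 0.0177 s⁻¹)
    target ⇌ isomer of the product (K = 14.0, k = 0.00796 s⁻¹)
    solid substrate ⇌ starting material, rate k5*(cs5 - [starting material]) while solid is left; crystals form when [starting material] > cs5 (solubility = 0.0530 M, k = 0.0505 s⁻¹)

The emptying time of 0.954 min falls inside that window, 0.0880 min after the top, where the solid substrate of this flask already stands at 0%. For the neighbour flask with 0.060 M of solid substrate, the same reckoning gives 0.572 min, which leaves 1.43 min to the longest time, against 1.05 min in this flask. The neighbour flask tops at 89.3% and falls by 35 percentage points, while this flask falls by 30 points. At the end of the neighbour flask target stands at 54.4% and the isomer of the product at 59.3%.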